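**Plan** (benzofuran numbering O1, C2, C3, C3a, C4–C7, C7a; C2' is the side-chain carbinol carbon; ring A is the dihydrofuran, ring B the carbocycle)
1. Retrosynthesis: the C5–prenyl bond is cut first; then O1–C7a, C3a–C4 and C4–C5 are cut together, with C4 leaving as CO, which opens rings A and B to an acyclic alkynol β-diketone.
2. The enabling feature is the enol-ether double bond C3a=C7a shared by rings A and B, with O1 on C7a and the C4 carbonyl on C3a (an alkyne that has taken up an oxygen and an acyl carbon), while C5 is the central carbon of a 1,3-dicarbonyl within six-ring reach of C4.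
3. The open chain is cut further at C5–C6 (aldehyde plus diazoketone) and at C3–C3a (acetylide plus terminal epoxide).
4. Forward: the epoxide piece (C2', C2, C3) and the alkyne piece (C3a, C7a, C7, C6) are made separately and joined at C3–C3a; the diketone is completed; rings A and B close in one step; C5 is prenylated; the silyl ether is removed.
5. Stereochemistry: C2 and C2' come from Katsuki–Sharpless epoxidation of nerol and Payne-type inversion at C2; C7 from ethyl (R)-3-hydroxybutanoate by two Fráter–Seebach alkylations; C5 by attack anti to the C7 prenyl group.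

Key step: step 14

Remark: the (2S,2'S) diol pattern of the target is the anti-addition pattern of a Z-alkene, so the epoxide/Payne route must start from nerol; geraniol would give the C2 epimer.
Remark: 19 and 21 are written as single tautomers and should exist largely as hydrogen-bonded enols; the CIP label at C7 of 21 (R) differs from that of 19 and 24 (S) only through the priority rules.

**Step 1**
Reactants: 1 nerol
Product: 2 (2R,3S)-2,3-epoxynerol
Conditions: Ti(OiPr)4 (5 mol%), D-(−)-diethyl tartrate (6 mol%), t-BuOOH, 4 Å MS, CH2Cl2, −20 °C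
Reagents that add atoms: tert-butyl hydroperoxide, CC(C)(C)OO
Why: Katsuki–Sharpless asymmetric epoxidation touches only the allylic 2,3-alkene, and the D-(−)-tartrate titanium complex should deliver oxygen to the face of the Z-allylic alcohol that gives the (2R,3S)-epoxide.

**Step 2**
Reactants: 2 (2R,3S)-2,3-epoxynerol
Product: 3 (2R,3S)-3,7-dimethyl-1-(phenylsulfanyl)oct-6-ene-2,3-diol
Conditions: PhSH (1.5 equiv, slow addition), 0.5 M aq NaOH, t-BuOH, 75 °C
Reagents that add atoms: thiophenol, Sc1ccccc1
Why: Payne rearrangement–opening: the C1 alkoxide opens the epoxide at the future C2 with inversion and thiolate captures the more reactive terminal epoxide at C1, while the tertiary C–O bond (future C2') is never broken.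

**Step 3**
Reactants: 3 (2R,3S)-3,7-dimethyl-1-(phenylsulfanyl)oct-6-ene-2,3-diol
Product: 5 (2S)-6-methyl-2-[(2S)-oxiran-2-yl]hept-5-en-2-ol, via sulfonium tetrafluoroborate 4 (not isolated)
Conditions: Me3OBF4, CH2Cl2, 0 °C → rt; then NaH (1.05 equiv), 0 °C
Reagents that add atoms: trimethyloxonium tetrafluoroborate, C[O+](C)C.F[B-](F)(F)F (its methyl group and counter-ion are found only in 4)
Why: S-methylation makes the sulfide a leaving group and the secondary alkoxide closes the oxirane by 3-exo-tet displacement at the primary carbon, which touches neither stereocentre; one equivalent of base leaves no alkoxide that could rearrange back to the internal epoxide.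

**Step 4**
Reactants: 5 (2S)-6-methyl-2-[(2S)-oxiran-2-yl]hept-5-en-2-ol
Product: 6 triethylsilyl ether of 5
Conditions: Et3SiOTf, 2,6-lutidine, CH2Cl2, −78 °C
Reagents that add atoms: triethylsilyl trifluoromethanesulfonate, CC[Si](CC)(CC)OS(=O)(=O)C(F)(F)F
Why: silyl triflate with a hindered pyridine base is the standard silylation of tertiary alcohols and at −78 °C should outrun any opening of the neighbouring epoxide.

**Step 5**
Reactants: 7 ethyl (3R)-3-hydroxybutanoate; 8 prenyl bromide
Product: 9 ethyl (2R,3R)-3-hydroxy-2-(3-methylbut-2-en-1-yl)butanoate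
Conditions: LiN(iPr)2 (2.2 equiv), THF, −50 → −20 °C; then 8, DMPU, −78 → 0 °C
Reagents that add atoms: none
Why: Fráter–Seebach alkylation: in the lithium-chelated alkoxide enolate the electrophile enters anti to the C3 methyl group, which should give the anti (2R,3R) product.

**Step 6**
Reactants: 9 ethyl (2R,3R)-3-hydroxy-2-(3-methylbut-2-en-1-yl)butanoate
Product: 10 ethyl (2S,3R)-3-hydroxy-2-methyl-2-(3-methylbut-2-en-1-yl)butanoate
Conditions: LiN(iPr)2 (2.3 equiv), THF, −78 → −20 °C; MeI, DMPU, −78 → 0 °C
Reagents that add atoms: iodomethane, CI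
Why: a second Fráter–Seebach alkylation of the now tetrasubstituted chelated enolate uses the same face, so methyl takes the site that prenyl took in step 5 and the quaternary centre becomes (2S); the minor epimer is removed by chromatography here, where it is still a diastereomer.

**Step 7**
Reactants: 10 ethyl (2S,3R)-3-hydroxy-2-methyl-2-(3-methylbut-2-en-1-yl)butanoate
Product: 11 ethyl (2S)-2-acetyl-2,5-dimethylhex-4-enoate
Conditions: Dess–Martin periodinane, NaHCO3, CH2Cl2, 0 °C → rt
Reagents that add atoms: none
Why: Dess–Martin oxidation of the secondary alcohol; the α-carbon is quaternary, so the β-keto ester cannot epimerise.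

**Step 8**
Reactants: 11 ethyl (2S)-2-acetyl-2,5-dimethylhex-4-enoate
Product: 13 ethyl (2S)-2-ethynyl-2,5-dimethylhex-4-enoate, via enol phosphate 12 (not isolated)
Conditions: LiN(iPr)2 (1.05 equiv), THF, −78 °C; ClP(O)(OEt)2, −78 → 0 °C; then LiN(iPr)2 (2.3 equiv), −78 → 0 °C; aq NH4Cl
Reagents that add atoms: diethyl chlorophosphate, CCOP(=O)(Cl)OCC (its phosphate group is found only in 12)
Why: methyl ketone to terminal alkyne by enol phosphate formation and base-induced elimination; the acetyl methyl is the only enolisable position and the quaternary neighbour excludes allene formation and loss of configuration.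

**Step 9**
Reactants: 13 ethyl (2S)-2-ethynyl-2,5-dimethylhex-4-enoate
Product: 14 (2S)-2-ethynyl-2,5-dimethylhex-4-en-1-ol
Conditions: LiAlH4, Et2O, 0 °C
Reagents that add atoms: none
Why: hydride reduction of the ester to the primary alcohol; the isolated alkyne and the trisubstituted alkene should be inert to LiAlH4 at 0 °C.

**Step 10**
Reactants: 15 2-methylpropanoyl chloride
Product: 16 1-diazo-3-methylbutan-2-one
Conditions: Me3SiCHN2 (2 equiv), MeCN/THF, 0 °C → rt
Reagents that add atoms: trimethylsilyldiazomethane, C[Si](C)(C)C=[N+]=[N-]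
Why: C-acylation of the diazomethane equivalent followed by chloride-induced desilylation (first stage of the Arndt–Eistert sequence) gives the α-diazo ketone.

**Step 11**
Reactants: 14 (2S)-2-ethynyl-2,5-dimethylhex-4-en-1-ol; 6 triethylsilyl-protected epoxide
Product: 17 alkynediol (primary C6 hydroxyl, secondary C2 hydroxyl, C2' silyl ether)
Conditions: 14 (1.2 equiv), n-BuLi (2.4 equiv), THF, −78 °C; BF3·OEt2 (2.5 equiv); 6, −78 °C; aq NH4Cl
Reagents that add atoms: none
Why: Yamaguchi–Hirao alkynylation: after double deprotonation the BF3-activated acetylide opens the epoxide at its CH2 terminus by SN2 without touching C2, the lithium alkoxide is a spectator, and at −78 °C neither silyl migration nor semipinacol rearrangement should intervene.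

**Step 12**
Reactants: 17 alkynediol
Product: 18 hydroxy aldehyde (C6 aldehyde)
Conditions: TEMPO (10 mol%), PhI(OAc)2 (1.1 equiv), CH2Cl2, rt
Reagents that add atoms: none
Why: oxoammonium-mediated oxidation selects the primary alcohol over the secondary one, which is further shielded by the adjacent quaternary silyloxy carbon.

**Step 13**
Reactants: 18 hydroxy aldehyde; 16 1-diazo-3-methylbutan-2-one
Product: 19 alkynol β-diketone
Conditions: SnCl2 (20 mol%), 16 (1.5 equiv), CH2Cl2, rt
Reagents that add atoms: none
Why: Roskamp-type homologation: the diazo carbon adds to the SnCl2-activated aldehyde and a 1,2-hydride shift with loss of N2 gives the β-diketone at the right oxidation level, under base-free conditions that tolerate the free C2 hydroxyl and exclude silyl migration.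

**Step 14**
Reactants: 19 alkynol β-diketone; 20 carbon monoxide
Product: 21 bicyclic enol triketone (C2'-O-triethylsilyl, C5 unsubstituted)
Conditions: PdI2 (5 mol%), KI (50 mol%), p-benzoquinone (1.5 equiv), CO (10 bar), MeCN, 40 °C
Reagents that add atoms: none
Why: Proposed new method: iodide-ligated divalent palladium binds the C3a≡C7a alkyne, the C2 hydroxyl adds anti to C7a (5-endo-dig, ring A) leaving a vinylpalladium on C3a, CO inserts to give the acylpalladium whose carbon is C4, and the enol carbon C5 of the tethered β-diketone is acylated (6-exo-trig, ring B) with release of zerovalent palladium, which benzoquinone and the two equivalents of HI return to PdI2. The closest known reactions are the PdI2/KI oxidative heterocyclisation–alkoxycarbonylation of alkynols, in which an alcohol takes the acylpalladium, and palladium-catalysed carbonylative cyclisations and acylations in which an acylpalladium is trapped by a stabilised 1,3-dicarbonyl enolate; joining the two in one oxidative cycle is the untested part. No stereocentre is created, and C2, C2' and C7 are not touched. Three selectivities are needed: oxypalladation by the C2 hydroxyl and no other oxygen, CO insertion before protonolysis of the vinylpalladium, and C- rather than O-acylation of the diketone. The first is secured by the triethylsilyl group on O2' (which removes the 5-exo-dig alternative) and by the free alcohol being a better nucleophile than the chelated enol oxygen, the second by CO pressure, and the third by the six-ring closure at C5 leading to the conjugated enol triketone, the most stable acylation product.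

**Step 15**
Reactants: 21 bicyclic enol triketone; 22 prenyl acetate
Product: 23 C2'-O-triethylsilyl ether of the target
Conditions: Pd(PPh3)4 (5 mol%), 22 (1.5 equiv), Et3N (1.5 equiv), THF, rt → 40 °C
Reagents that add atoms: none
Why: Tsuji–Trost allylic alkylation: the stabilised triketone enolate attacks the unsubstituted terminus of the 1,1-dimethylallyl palladium cation, reversible O-allylation drains to C5, and approach anti to the larger C7 prenyl group (syn to the C7 methyl) should favour the (5R) epimer.

**Step 16**
Reactants: 23 C2'-O-triethylsilyl ether of the target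
Product: 24 target compound
Conditions: HF·pyridine, pyridine, THF, 0 °C → rt
Reagents that add atoms: none
Why: fluoride-driven Si–O cleavage under buffered, non-basic conditions frees the tertiary alcohol without the retro-Claisen cleavage that hydroxide or unbuffered fluoride could cause at the non-enolisable triketone.

**Compound list**
1 | nerol, (2Z)-3,7-dimethylocta-2,6-dien-1-ol | CC(C)=CCC/C(C)=C\CO | starting material
2 | [(2R,3S)-3-methyl-3-(4-methylpent-3-en-1-yl)oxiran-2-yl]methanol | CC(C)=CCC[C@]1(C)O[C@@H]1CO | intermediate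
3 | (2R,3S)-3,7-dimethyl-1-(phenylsulfanyl)oct-6-ene-2,3-diol | CC(C)=CCC[C@](C)(O)[C@@H](O)CSc1ccccc1 | intermediate
4 | [(2R,3S)-2,3-dihydroxy-3,7-dimethyloct-6-en-1-yl](methyl)phenylsulfonium tetrafluoroborate (both configurations at sulfur) | CC(C)=CCC[C@](C)(O)[C@@H](O)C[S+](C)c1ccccc1.F[B-](F)(F)F | intermediate (not isolated)
5 | (2S)-6-methyl-2-[(2S)-oxiran-2-yl]hept-5-en-2-ol | CC(C)=CCC[C@](C)(O)[C@@H]1CO1 | intermediate
6 | triethyl{[(2S)-6-methyl-2-[(2S)-oxiran-2-yl]hept-5-en-2-yl]oxy}silane | CC(C)=CCC[C@](C)(O[Si](CC)(CC)CC)[C@@H]1CO1 | intermediate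
7 | ethyl (3R)-3-hydroxybutanoate | CCOC(=O)C[C@@H](C)O | starting material
8 | prenyl bromide, 1-bromo-3-methylbut-2-ene | CC(C)=CCBr | starting material
9 | ethyl (2R,3R)-3-hydroxy-2-(3-methylbut-2-en-1-yl)butanoate | CCOC(=O)[C@H](CC=C(C)C)[C@@H](C)O | intermediate
10 | ethyl (2S,3R)-3-hydroxy-2-methyl-2-(3-methylbut-2-en-1-yl)butanoate | CCOC(=O)[C@@](C)(CC=C(C)C)[C@@H](C)O | intermediate
11 | ethyl (2S)-2-acetyl-2,5-dimethylhex-4-enoate | CCOC(=O)[C@@](C)(CC=C(C)C)C(C)=O | intermediate
12 | ethyl (2S)-2-{1-[(diethoxyphosphoryl)oxy]ethenyl}-2,5-dimethylhex-4-enoate | CCOC(=O)[C@@](C)(CC=C(C)C)C(=C)OP(=O)(OCC)OCC | intermediate (not isolated)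
13 | ethyl (2S)-2-ethynyl-2,5-dimethylhex-4-enoate | CCOC(=O)[C@@](C)(CC=C(C)C)C#C | intermediate
14 | (2S)-2-ethynyl-2,5-dimethylhex-4-en-1-ol | OC[C@@](C)(CC=C(C)C)C#C | intermediate
15 | 2-methylpropanoyl chloride | CC(C)C(Cl)=O | starting material
16 | 1-diazo-3-methylbutan-2-one | CC(C)C(=O)C=[N+]=[N-] | intermediate
17 | (2S,6S,7S)-2,7,11-trimethyl-2-(3-methylbut-2-en-1-yl)-7-[(triethylsilyl)oxy]dodec-10-en-3-yne-1,6-diol | CC(C)=CCC[C@](C)(O[Si](CC)(CC)CC)[C@@H](O)CC#C[C@](C)(CC=C(C)C)CO | intermediate
18 | (2S,6S,7S)-6-hydroxy-2,7,11-trimethyl-2-(3-methylbut-2-en-1-yl)-7-[(triethylsilyl)oxy]dodec-10-en-3-ynal | CC(C)=CCC[C@](C)(O[Si](CC)(CC)CC)[C@@H](O)CC#C[C@](C)(CC=C(C)C)C=O | intermediate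
19 | (6S,10S,11S)-10-hydroxy-2,6,11,15-tetramethyl-6-(3-methylbut-2-en-1-yl)-11-[(triethylsilyl)oxy]hexadec-14-en-7-yne-3,5-dione | CC(C)=CCC[C@](C)(O[Si](CC)(CC)CC)[C@@H](O)CC#C[C@](C)(CC=C(C)C)C(=O)CC(=O)C(C)C | intermediate
20 | carbon monoxide | [C-]#[O+] | starting material
21 | (2S,7R)-6-hydroxy-7-methyl-7-(3-methylbut-2-en-1-yl)-5-(2-methylpropanoyl)-2-[(2S)-6-methyl-2-[(triethylsilyl)oxy]hept-5-en-2-yl]-3,7-dihydro-1-benzofuran-4(2H)-one (C7 arranged as in 19) | CC(C)=CCC[C@](C)(O[Si](CC)(CC)CC)[C@@H]1CC2=C(O1)[C@](C)(CC=C(C)C)C(O)=C(C(=O)C(C)C)C2=O | intermediate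
22 | prenyl acetate, 3-methylbut-2-en-1-yl acetate | CC(C)=CCOC(C)=O | starting material
23 | (2S,5R,7S)-7-methyl-5,7-bis(3-methylbut-2-en-1-yl)-5-(2-methylpropanoyl)-2-[(2S)-6-methyl-2-[(triethylsilyl)oxy]hept-5-en-2-yl]-2,3-dihydro-1-benzofuran-4,6(5H,7H)-dione | CC(C)=CCC[C@](C)(O[Si](CC)(CC)CC)[C@@H]1CC2=C(O1)[C@](C)(CC=C(C)C)C(=O)[C@](CC=C(C)C)(C(=O)C(C)C)C2=O | intermediate
24 | (2S,5R,7S)-2-[(2S)-2-hydroxy-6-methylhept-5-en-2-yl]-7-methyl-5,7-bis(3-methylbut-2-en-1-yl)-5-(2-methylpropanoyl)-2,3-dihydro-1-benzofuran-4,6(5H,7H)-dione | CC(C)=CCC[C@](C)(O)[C@@H]1CC2=C(O1)[C@](C)(CC=C(C)C)C(=O)[C@](CC=C(C)C)(C(=O)C(C)C)C2=O | target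

**Step count**
Total: 16 steps. Longest linear sequence: 11 steps (7 to 24 through steps 5–9 and 11–16).

**Steps most likely to fail**

Step 14. The acylpalladium may be taken by the enol oxygen instead of C5, the vinylpalladium may be protonated before CO inserts, or the diketone enol oxygen may compete with the C2 hydroxyl for the alkyne. The fallback divides the cascade into two known reactions. Starting from 19, PdI2/KI-catalysed oxidative heterocyclisation–methoxycarbonylation (CO/air, MeOH) should give the methyl 4,5-dihydrofuran-3-carboxylate F1, in which O1–C7a and C3a–C4 already exist. Treatment of F1 with KOt-Bu in THF would then close ring B by an intramolecular Claisen (Dieckmann-type) condensation of C5 onto the ester, and acidification returns the route to 21.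

Step 13. Addition of the diazo carbon to the α-quaternary aldehyde may be slow, so that diazoketone decomposition or a 1,2-carbon shift competes with the hydride shift. The fallback starts from 18. Silylation of the C2 hydroxyl (Et3SiOTf, 2,6-lutidine) would give the bis-silyl aldehyde F2. Aldol addition of the lithium enolate of 3-methylbutan-2-one (LiN(iPr)2, THF, −78 °C) would give the β-hydroxy ketone F3 as an inconsequential mixture of carbinol epimers. Dess–Martin oxidation would give the bis-silyl β-diketone F4, and PPTS in MeOH at 0 °C should remove only the less hindered secondary silyl ether, returning to 19.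

Step 15. Facial selectivity at C5 may be poor because methyl and prenyl on C7 differ little in size, and attack at the substituted allyl terminus may compete. The fallback starts from 21 and moves stereocontrol to the catalyst with the simpler allyl unit. Asymmetric allylic alkylation with allyl acetate, Pd2(dba)3 and the enantiomer of the DACH-phenyl bis(2-diphenylphosphinobenzamide) ligand that reinforces the substrate preference should give the C5-allyl triketone F5. Olefin cross-metathesis of F5 with 2-methylbut-2-ene (second-generation Grubbs catalyst) would convert allyl into prenyl, the existing trisubstituted alkenes being inert or exchanging degenerately, and returns to 23.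

**Further compounds**
F1 | step 14 | methyl (5S)-5-[(2S)-6-methyl-2-[(triethylsilyl)oxy]hept-5-en-2-yl]-2-[(5S)-2,5,9-trimethyl-6,8-dioxodec-2-en-5-yl]-4,5-dihydrofuran-3-carboxylate | CC(C)=CCC[C@](C)(O[Si](CC)(CC)CC)[C@@H]1CC(C(=O)OC)=C(O1)[C@](C)(CC=C(C)C)C(=O)CC(=O)C(C)C
F2 | step 13 | (2S,6S,7S)-2,7,11-trimethyl-2-(3-methylbut-2-en-1-yl)-6,7-bis[(triethylsilyl)oxy]dodec-10-en-3-ynal | CC(C)=CCC[C@](C)(O[Si](CC)(CC)CC)[C@@H](O[Si](CC)(CC)CC)CC#C[C@](C)(CC=C(C)C)C=O
F3 | step 13 | (6S,10S,11S)-5-hydroxy-2,6,11,15-tetramethyl-6-(3-methylbut-2-en-1-yl)-10,11-bis[(triethylsilyl)oxy]hexadec-14-en-7-yn-3-one (both C5 epimers) | CC(C)=CCC[C@](C)(O[Si](CC)(CC)CC)[C@@H](O[Si](CC)(CC)CC)CC#C[C@](C)(CC=C(C)C)C(O)CC(=O)C(C)C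
F4 | step 13 | (6S,10S,11S)-2,6,11,15-tetramethyl-6-(3-methylbut-2-en-1-yl)-10,11-bis[(triethylsilyl)oxy]hexadec-14-en-7-yne-3,5-dione | CC(C)=CCC[C@](C)(O[Si](CC)(CC)CC)[C@@H](O[Si](CC)(CC)CC)CC#C[C@](C)(CC=C(C)C)C(=O)CC(=O)C(C)C
F5 | step 15 | (2S,5R,7S)-7-methyl-7-(3-methylbut-2-en-1-yl)-5-(2-methylpropanoyl)-5-(prop-2-en-1-yl)-2-[(2S)-6-methyl-2-[(triethylsilyl)oxy]hept-5-en-2-yl]-2,3-dihydro-1-benzofuran-4,6(5H,7H)-dione | CC(C)=CCC[C@](C)(O[Si](CC)(CC)CC)[C@@H]1CC2=C(O1)[C@](C)(CC=C(C)C)C(=O)[C@](CC=C)(C(=O)C(C)C)C2=O
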